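(The runs are calculated from invented constants, noise included.)

The ratio I started from was late slope over early slope in elm: product rose at 0.0735 /min of the substrate charge up to the first reading, then at 0.0220 /min over the last readings, a ratio of 0.299. Stray impurity over catalyst gives a surviving share of 0.320, beside that ratio, so by this ratio I could not tell catalyst loss from partner loss. I assumed that catalyst loss ended before the first reading and that the slope followed the partner share, the free fraction of the partner charge. The early slope then served as the rate per partner share.

all flasks: stray impurity 0.68 mM
- elm: substrate 0.20 M; partner 0.19 M; protic impurity 0.20 M; free catalyst 1 mM; run made earlier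
- alder: substrate 0.13 M; partner 0.19 M; protic impurity 0.20 M; free catalyst 1 mM; run made earlier
- cedar: substrate 0.30 M; partner 0.19 M; protic impurity 0.20 M; free catalyst 1 mM; run made earlier
- red: substrate 0.20 M (fed, over 5.00 min); partner 0.190 M; protic impurity 0.200 M; free catalyst 1.0 mM; all but substrate at the start; substrate goes in evenly over 5.00 min, the run ends at 5.0 min; time 5.0 min
- green: substrate 0.20 M; partner 0.190 M; protic impurity 0.200 M; free catalyst 1.0 mM; a single well-mixed tank run continuously and read at steady state, 5.0 min in it on average
- blue: substrate 0.20 M; partner 0.190 M; protic impurity 0.200 M; free catalyst 1.0 mM; one stirred flow tank at steady state, fed with the mixture as stated, mean residence time 15.0 min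
- grey: substrate 0.20 M; partner 0.190 M; protic impurity 0.200 M; free catalyst 1.0 mM; everything together in a closed stirred flask, run for 5.0 min; time 5.0 min

| run | time / min | product / % |
|---|---|---|
| elm | 0.667 | 4.9 |
| elm | 1.33 | 8.3 |
| elm | 2.00 | 11.2 |
| elm | 3.00 | 13.8 |
| elm | 4.00 | 16.0 |
| elm | 5.00 | 18.2 |
| alder | 0.417 | 3.8 |
| alder | 0.833 | 7.0 |
| alder | 1.33 | 10.2 |
| alder | 1.50 | 11.1 |
| alder | 2.00 | 13.6 |
| alder | 2.50 | 15.5 |
| alder | 3.00 | 16.7 |
| cedar | 0.167 | 0.9 |
| cedar | 0.500 | 2.5 |
| cedar | 0.833 | 4.8 |
| cedar | 1.33 | 6.0 |
| cedar | 2.00 | 8.9 |
| cedar | 2.50 | 9.7 |
| cedar | 3.00 | 11.0 |

(scatter of a reading: 0.3 percentage points)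

- the stated concentrations are those of everything mixed, before any reaction; amounts are the same in each set-up
- steps under discussion: partner + free catalyst <-> catalyst intermediate A; substrate + catalyst intermediate A -> catalyst intermediate B; catalyst intermediate B -> free catalyst + product; partner + protic impurity -> quenched reagent; free catalyst + stray impurity -> spent catalyst
- the feed brings no volume worth counting
- the earlier runs were made in a closed, stirred flask

- the set-up with the highest amount of product at the outlet or at the end, in percent of the substrate put in ("none" if the first two lie within 2 percentage points) (red / green / blue / grey / none)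
- amount of product at the outlet or at the end, in percent of the substrate put in, red
- amount of product at the outlet or at the end, in percent of the substrate put in, green
- amount of product at the outlet or at the end, in percent of the substrate put in, blue
- amount of product at the outlet or at the end, in percent of the substrate put in, grey

Protic impurity stood at 1.05 of the partner charge, so I let partner share fall as one over one plus time over a clock. The ratio at 4.00 min gave a clock of 1.71 min. Blue's residence time is 8.77 clocks, and I took its product as rate per share times residence time times share. Product takes partner too, a term of 1.16 times the share.

| Blue bound | Protic, as fraction of partner charge | Partner share | Product |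
|---|---|---|---|
| Above | equal to partner share | 0.236 | 26.0% |
| Below | held high, pseudo-first-order | 0.141 | 15.5% |

The lower bound's protic level, 0.563, came from the upper bound's partner balance. The bracket's midpoint, 20.8%, exceeded elm's last reading of 18.2%, my figure for grey, so I put blue above grey, though the lower bound stood below that reading; red and green I did not reckon.

The forecast chose blue, with 8.5% for red, 15.5% for green, 18.2% for grey and 27% for blue, above my bracket, “despite partner loss”.

The flask gave 10.1% in red, 15.6% in green, 17.8% in grey and blue as best, with 23.1% in blue, inside the bracket.

    partner + free catalyst ⇌ catalyst intermediate A (K = 2.39 /M, k = 9.88 /M/s)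
    substrate + catalyst intermediate A → catalyst intermediate B (k = 29.7 /M/s)
    catalyst intermediate B → free catalyst + product (k = 7.90 /s)
    partner + protic impurity → quenched reagent (k = 0.0425 /M/s)
    free catalyst + stray impurity → spent catalyst (k = 15300 /M/s)

Partner quenching ran alongside the catalytic cycle, with a partner half-life by that path of 1.4 min at charged concentrations in grey. At steady state, green held 35.2% of its partner charge and made 0.0884 /min per partner share, above the elm reading, while blue held 17.2% and made 0.0894 /min per partner share.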